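(The earlier runs and the new flask are calculated with made-up constants, and the scatter is random.)

**Decisive loss.** Start from 62.2%: that much substrate has left the north-east flask at 2.00 min, with 0.117 equiv of reagent fed. So treat substrate as consuming itself, two at a turn. That is a second-order decay, whose first half-life is the inverse of its constant times the starting concentration.

| flask | substrate | reagent | temperature | remark | time |
|---|---|---|---|---|---|
| north-west | 0.025 M | 0.70 equiv (fed, over 12 min) | −25 °C | run made earlier |  |
| north-east | 0.10 M | 0.70 equiv (fed, over 12 min) | −5 °C | run made earlier |  |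
| south-east | 0.050 M | 1 equiv (fed, over 12 min) | −25 °C | run made earlier |  |
| teal | 0.050 M | 0.700 equiv | 10 °C | everything together at the start | 30 min |
| red | 0.050 M | 0.700 equiv (fed, over 12 min) | −20 °C |  | 30 min |

- north-west (time / min: target / %, substrate / %): 4.00: 0.9, 81.0; 10.0: 4.9, 58.9; 20.0: 12.7, 37.1; 30.0: 15.6, 26.6
- north-east (time / min: target / %, substrate / %): 2.00: 2.8, 37.8; 5.00: 5.0, 18.1; 10.0: 6.6, 8.2; 15.0: 6.7, 5.5
- south-east (time / min: target / %, substrate / %): 2.50: 0.8, 77.0; 6.00: 5.2, 54.5; 12.0: 14.5, 31.2; 30.0: 23.5, 10.9

(standard deviation of a reading: 0.5 percentage points)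

- a reading of substrate is of its free form alone

* which of the two ends with the higher amount of target, in percent of the substrate charged ("neither" if they lie within 2 percentage points) (teal / red / neither)
* target at the end, in percent of the substrate charged, teal
* target at the end, in percent of the substrate charged, red

**Inputs in turn.** Time and concentration are given, so take them as they stand. Next test the cold constant, read from the first substrate reading. It reads 2.35 M⁻¹ min⁻¹ in the north-west run and 2.39 M⁻¹ min⁻¹ in the south-east run at twice the concentration. Each is one scattered reading, and each also counts any substrate taken by the fed reagent, so hold this input as a rough reading. Now test the temperature. The north-east reading gives 8.23 M⁻¹ min⁻¹, a factor 3.51 over the cold constant. Freeze teal at that constant and its count below is still 12.3, so the extrapolation moves the size, not the order.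

**The count.** Extrapolate by that factor: teal 21.1 M⁻¹ min⁻¹, red 3.21 M⁻¹ min⁻¹. The half-lives are 0.948 min and 6.23 min, so teal runs 31.6 of them and red 4.82. This half-life count, run time over first half-life, leaves one over one plus the count: teal 3.07%, red 17.2%. Expect red to keep more substrate; this count speaks of substrate, not of target.

**The forecast.** It says red, with teal 9% and red 15.5%, and holds that “reagent must be dying, strongly with temperature”.

**The flask.** Teal ends at 1.03%, red at 16.5%: red is higher.

    2 substrate → self-condensation product (k = 1.50 M⁻¹ min⁻¹, Ea = 35.0 kJ mol⁻¹)
    substrate + reagent ⇌ isomer of the product (K = 81.0 M⁻¹, k = 0.800 M⁻¹ min⁻¹, Ea = 44.0 kJ mol⁻¹, ΔH = −44.0 kJ mol⁻¹)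
    substrate + reagent ⇌ target (K = 63.0 M⁻¹, k = 2.10 M⁻¹ min⁻¹, Ea = 53.0 kJ mol⁻¹, ΔH = −47.0 kJ mol⁻¹)
    (constants at −20 °C)

**Falling back.** Teal's target drains because it falls back to substrate and reagent: without that return teal ends at 62.0% instead of 1.03%. Teal's free substrate stands at 5.14% against the reckoned 3.07%. Carry the count to 50 min: it reaches 52.7, so substrate should shrink by a factor 1.65, and in that neighbour of teal target stands at 0.653%, lower by a factor 1.58.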